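**Retrosynthetic overview**
- The target comes from a 5-chloro-7-hydroxy-6,8-dione (azaphilone) by hydroxyl-directed reduction of the C8 ketone; the chlorine is put on C5 of the azaphilone just before.
- The azaphilone comes from a 2-alkynylbenzaldehyde: gold 6-endo cycloisomerization closes the pyran ring, then singlet-oxygen photooxygenation forms the key C7–O bond and dearomatizes the carbocycle.
- The 2-alkynylbenzaldehyde comes from Sonogashira coupling of 6-bromo-2,4-dihydroxy-3-methylbenzaldehyde with an (E)-enyne diol.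
- The enyne diol comes from L-isoleucine: C4' and C5' are bought, C3' is set by Cram-chelate MeMgBr addition to an α'-hydroxy diynone, and the E-alkene by hydroxyl-directed LiAlH4 reduction.
- Ring order: benzene ring (bought), then pyran ring, then the dearomatized carbocycle. C7 is not facially controlled; its two epimers are separated as diastereomers after step 9.

Assumption: 1,4-bis(trimethylsilyl)buta-1,3-diyne and 5-bromo-1,3-dimethoxy-2-methylbenzene are taken as commercial; ring locants (C1 to C8a) follow isochromene numbering and primed locants the heptenyl side chain.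

**Route**

Step 1
Reactants: 1 L-isoleucine
Product: 2 (2S,3S)-2-hydroxy-3-methylpentanoic acid
Conditions: NaNO2, 1 M aq H2SO4, 0 °C to rt
Reagents that add atoms: water, O
Why: Diazotization of the α-amino acid (hydroxy-dediazoniation) runs through an α-lactone, so two inversions give net retention at C2, and the bought C3 centre is untouched.

Step 2
Reactants: 2 (2S,3S)-2-hydroxy-3-methylpentanoic acid
Product: 3 (5S)-5-[(2S)-butan-2-yl]-2,2-dimethyl-1,3-dioxolan-4-one
Conditions: 2,2-dimethoxypropane, p-TsOH·H2O (cat.), acetone, rt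
Reagents that add atoms: 2,2-dimethoxypropane, COC(C)(C)OC
Why: Acid-catalysed acetalization to a 1,3-dioxolan-4-one masks the alcohol and activates the carboxyl in one operation without touching either stereocentre.

Step 3
Reactants: 3 (5S)-5-[(2S)-butan-2-yl]-2,2-dimethyl-1,3-dioxolan-4-one; 4 1,4-bis(trimethylsilyl)buta-1,3-diyne
Product: 6 (6S,7S)-6-hydroxy-7-methyl-1-(trimethylsilyl)nona-1,3-diyn-5-one, via lithium (trimethylsilyl)butadiynide 5 (not isolated)
Conditions: 4, MeLi·LiBr, THF, rt; then 3, −78 °C; then AcOH, −78 °C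
Reagents that add atoms: none
Why: Silicon–lithium exchange gives the mono-lithio diyne, whose nucleophilic acyl substitution on the dioxolanone stops at a stable tetrahedral alkoxide (Weinreb-like) that releases acetone and the α'-hydroxy ynone only on the cold acidic quench, so the α-centre is kept.

Step 4
Reactants: 6 (6S,7S)-6-hydroxy-7-methyl-1-(trimethylsilyl)nona-1,3-diyn-5-one
Product: 7 (5R,6S,7S)-5,7-dimethyl-1-(trimethylsilyl)nona-1,3-diyne-5,6-diol
Conditions: MeMgBr (3 equiv), Et2O/CH2Cl2, −78 °C; then H2O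
Reagents that add atoms: methylmagnesium bromide, C[Mg]Br
Why: Cram-chelate (cyclic model) Grignard 1,2-addition: the first equivalent makes the magnesium alkoxide, which chelates the ketone oxygen, and methyl adds to the face opposite the sec-butyl group, setting the tertiary carbinol as 5R (C3' of the target).

Step 5
Reactants: 7 (5R,6S,7S)-5,7-dimethyl-1-(trimethylsilyl)nona-1,3-diyne-5,6-diol
Product: 9 (3E,5R,6S,7S)-5,7-dimethylnon-3-en-1-yne-5,6-diol, via silylated enyne diol 8 (not isolated)
Conditions: LiAlH4, THF, 0 °C to rt; then H2O; then K2CO3 (cat.), MeOH, rt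
Reagents that add atoms: none
Why: Hydroxyl-directed trans-hydroalumination of the propargylic alkyne gives only the E-alkene and leaves the distal alkyne, and base-catalysed methanolysis then removes the alkynyl silane.

Step 6
Reactants: 10 5-bromo-1,3-dimethoxy-2-methylbenzene
Product: 11 6-bromo-2,4-dimethoxy-3-methylbenzaldehyde
Conditions: POCl3, DMF, 0 to 90 °C; then H2O
Reagents that add atoms: N,N-dimethylformamide, CN(C)C=O; water, O
Why: Vilsmeier–Haack formylation attacks the only open position, which is ortho to one methoxy group and para to the other.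

Step 7
Reactants: 11 6-bromo-2,4-dimethoxy-3-methylbenzaldehyde
Product: 12 6-bromo-2,4-dihydroxy-3-methylbenzaldehyde
Conditions: BBr3, CH2Cl2, −78 °C to rt; then H2O
Reagents that add atoms: none
Why: Lewis-acid aryl methyl ether cleavage with BBr3 frees both phenols, which are needed for the quinoid chemistry of step 9.

Step 8
Reactants: 12 6-bromo-2,4-dihydroxy-3-methylbenzaldehyde; 9 (3E,5R,6S,7S)-5,7-dimethylnon-3-en-1-yne-5,6-diol
Product: 13 2,4-dihydroxy-6-[(3E,5R,6S,7S)-5,6-dihydroxy-5,7-dimethylnon-3-en-1-yn-1-yl]-3-methylbenzaldehyde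
Conditions: Pd(PPh3)2Cl2 (5 mol%), CuI (10 mol%), Et3N, DMF, 55 °C, degassed
Reagents that add atoms: none
Why: Sonogashira coupling at the C–Br bond activated by the ortho formyl group tolerates the free phenols and the diol and keeps the E-enyne geometry.

Step 9
Reactants: 13 2,4-dihydroxy-6-[(3E,5R,6S,7S)-5,6-dihydroxy-5,7-dimethylnon-3-en-1-yn-1-yl]-3-methylbenzaldehyde
Product: 16 (7R)-3-[(1E,3R,4S,5S)-3,4-dihydroxy-3,5-dimethylhept-1-en-1-yl]-7-hydroxy-7-methyl-6H-isochromene-6,8(7H)-dione, via quinoid anhydrobase 14 (not isolated), via C7 hydroperoxide 15 (not isolated)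
Conditions: Ph3PAuNTf2 (5 mol%), CH2Cl2, rt; then O2 (1 atm), tetraphenylporphyrin (1 mol%), green LEDs, −40 °C; then Me2S, −40 °C to rt
Reagents that add atoms: dioxygen, O=O
Why: Proposed new method: monovalent-gold 6-endo-dig cycloisomerization of the 2-alkynylbenzaldehyde (known) gives the neutral quinoid anhydrobase 14, whose C7 is the central carbon of an enolized 1,3-dicarbonyl and carries the largest HOMO coefficient, so electrophilic singlet oxygen should add there in an ene-type step that takes the enol hydrogen and gives hydroperoxide 15, which Me2S reduces to the tertiary alcohol; the closest known reaction types are the singlet-oxygen α-hydroxylation of enolized β-dicarbonyls and the photooxygenative dearomatization of phenols, not yet shown on a 2-benzopyrylium anhydrobase; the step forms the C7–O bond and dearomatizes the carbocycle, but the flat chromophore has no nearby stereocentre, so both C7 epimers form in about equal amounts and (7R)-16 is separated from its diastereomer by chromatography (the unwanted epimer can be returned to 14 with Zn in AcOH).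

Step 10
Reactants: 16 (7R)-3-[(1E,3R,4S,5S)-3,4-dihydroxy-3,5-dimethylhept-1-en-1-yl]-7-hydroxy-7-methyl-6H-isochromene-6,8(7H)-dione
Product: 17 (7S)-5-chloro-3-[(1E,3R,4S,5S)-3,4-dihydroxy-3,5-dimethylhept-1-en-1-yl]-7-hydroxy-7-methyl-6H-isochromene-6,8(7H)-dione
Conditions: N-chlorosuccinimide, MeCN, 0 °C to rt
Reagents that add atoms: N-chlorosuccinimide, O=C1CCC(=O)N1Cl
Why: Electrophilic chlorination (enaminone-type α-halogenation) goes to C5, the most nucleophilic carbon of the vinylogous ester, as is typical of azaphilones; C7 keeps its geometry and only its descriptor changes.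

Step 11
Reactants: 17 (7S)-5-chloro-3-[(1E,3R,4S,5S)-3,4-dihydroxy-3,5-dimethylhept-1-en-1-yl]-7-hydroxy-7-methyl-6H-isochromene-6,8(7H)-dione
Product: 18 (7S,8R)-5-chloro-3-[(1E,3R,4S,5S)-3,4-dihydroxy-3,5-dimethylhept-1-en-1-yl]-7,8-dihydroxy-7-methyl-7,8-dihydro-6H-isochromen-6-one
Conditions: Me4NBH(OAc)3, MeCN/AcOH, −30 °C; then H2O
Reagents that add atoms: none
Why: Hydroxyl-directed Saksena–Evans reduction: the 7-OH binds boron and delivers hydride intramolecularly to the syn face of the more ketone-like C8 carbonyl (C6 is a deactivated doubly vinylogous ester), giving the trans-7,8-diol, that is 8R.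

**Compound list**
1 | L-isoleucine | CC[C@H](C)[C@H](N)C(=O)O | starting material
2 | (2S,3S)-2-hydroxy-3-methylpentanoic acid | CC[C@H](C)[C@H](O)C(=O)O | intermediate
3 | (5S)-5-[(2S)-butan-2-yl]-2,2-dimethyl-1,3-dioxolan-4-one | CC[C@H](C)[C@@H]1OC(C)(C)OC1=O | intermediate
4 | 1,4-bis(trimethylsilyl)buta-1,3-diyne | C[Si](C)(C)C#CC#C[Si](C)(C)C | starting material
5 | lithium (trimethylsilyl)butadiynide | [Li]C#CC#C[Si](C)(C)C | intermediate
6 | (6S,7S)-6-hydroxy-7-methyl-1-(trimethylsilyl)nona-1,3-diyn-5-one | CC[C@H](C)[C@H](O)C(=O)C#CC#C[Si](C)(C)C | intermediate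
7 | (5R,6S,7S)-5,7-dimethyl-1-(trimethylsilyl)nona-1,3-diyne-5,6-diol | CC[C@H](C)[C@H](O)[C@](C)(O)C#CC#C[Si](C)(C)C | intermediate
8 | (3E,5R,6S,7S)-5,7-dimethyl-1-(trimethylsilyl)non-3-en-1-yne-5,6-diol (silylated enyne diol) | CC[C@H](C)[C@H](O)[C@](C)(O)/C=C/C#C[Si](C)(C)C | intermediate
9 | (3E,5R,6S,7S)-5,7-dimethylnon-3-en-1-yne-5,6-diol | CC[C@H](C)[C@H](O)[C@](C)(O)/C=C/C#C | intermediate
10 | 5-bromo-1,3-dimethoxy-2-methylbenzene | COc1cc(Br)cc(OC)c1C | starting material
11 | 6-bromo-2,4-dimethoxy-3-methylbenzaldehyde | COc1cc(Br)c(C=O)c(OC)c1C | intermediate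
12 | 6-bromo-2,4-dihydroxy-3-methylbenzaldehyde | Oc1cc(Br)c(C=O)c(O)c1C | intermediate
13 | 2,4-dihydroxy-6-[(3E,5R,6S,7S)-5,6-dihydroxy-5,7-dimethylnon-3-en-1-yn-1-yl]-3-methylbenzaldehyde | CC[C@H](C)[C@H](O)[C@](C)(O)/C=C/C#Cc1cc(O)c(C)c(O)c1C=O | intermediate
14 | 3-[(1E,3R,4S,5S)-3,4-dihydroxy-3,5-dimethylhept-1-en-1-yl]-8-hydroxy-7-methyl-6H-isochromen-6-one (quinoid anhydrobase) | CC[C@H](C)[C@H](O)[C@](C)(O)/C=C/C1=CC2=CC(=O)C(C)=C(O)C2=CO1 | intermediate
15 | (7R)-3-[(1E,3R,4S,5S)-3,4-dihydroxy-3,5-dimethylhept-1-en-1-yl]-7-hydroperoxy-7-methyl-6H-isochromene-6,8(7H)-dione (C7 hydroperoxide, formed together with its C7 epimer) | CC[C@H](C)[C@H](O)[C@](C)(O)/C=C/C1=CC2=CC(=O)[C@@](C)(OO)C(=O)C2=CO1 | intermediate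
16 | (7R)-3-[(1E,3R,4S,5S)-3,4-dihydroxy-3,5-dimethylhept-1-en-1-yl]-7-hydroxy-7-methyl-6H-isochromene-6,8(7H)-dione | CC[C@H](C)[C@H](O)[C@](C)(O)/C=C/C1=CC2=CC(=O)[C@@](C)(O)C(=O)C2=CO1 | intermediate
17 | (7S)-5-chloro-3-[(1E,3R,4S,5S)-3,4-dihydroxy-3,5-dimethylhept-1-en-1-yl]-7-hydroxy-7-methyl-6H-isochromene-6,8(7H)-dione | CC[C@H](C)[C@H](O)[C@](C)(O)/C=C/C1=CC2=C(Cl)C(=O)[C@@](C)(O)C(=O)C2=CO1 | intermediate
18 | (7S,8R)-5-chloro-3-[(1E,3R,4S,5S)-3,4-dihydroxy-3,5-dimethylhept-1-en-1-yl]-7,8-dihydroxy-7-methyl-7,8-dihydro-6H-isochromen-6-one (CNP0133971.3) | CC[C@H](C)[C@H](O)[C@](C)(O)/C=C/C1=CC2=C(Cl)C(=O)[C@@](C)(O)[C@H](O)C2=CO1 | target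

**Totals and risks**

Total step count: 11. Longest linear sequence: 9 steps (steps 1 to 5, then 8 to 11, from L-isoleucine); the arene branch is steps 6 and 7.

The three steps most likely to fail:

Step 4 (chelate-controlled methyl addition to the unprotected α'-hydroxy ynone; risks are cyclization of the alkoxide onto the ynone, conjugate addition and weak facial control). The fallback sets out from 6 and replaces alkoxide chelation by an ether-chelate with a removable group. 6 is treated with 4-methoxybenzyl trichloroacetimidate and catalytic camphorsulfonic acid to give (6S,7S)-6-[(4-methoxybenzyl)oxy]-7-methyl-1-(trimethylsilyl)nona-1,3-diyn-5-one F1. MeMgBr in CH2Cl2 at −78 °C then adds under classical Cram-chelate control to give (5R,6S,7S)-6-[(4-methoxybenzyl)oxy]-5,7-dimethyl-1-(trimethylsilyl)nona-1,3-diyn-5-ol F2. DDQ in wet CH2Cl2 removes the benzyl ether, and the route is rejoined at 7.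

Step 9 (the proposed photooxygenation; risks are attack of singlet oxygen on the dienyl ether part of the chromophore and photobleaching). The fallback uses known chemistry and sets out from 13. Au(OAc)3 (5 mol%) in 1,2-dichloroethane/trifluoroacetic acid at 0 °C to rt gives the 2-benzopyrylium salt 3-[(1E,3R,4S,5S)-3,4-dihydroxy-3,5-dimethylhept-1-en-1-yl]-6,8-dihydroxy-7-methylisochromenylium trifluoroacetate F3. This is oxidized in the same flask with the pentavalent iodine reagent IBX and Bu4NI, the established oxygenation of benzopyrylium salts to azaphilones. Both C7 epimers form again and are separated as before; the route is rejoined at 16.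

Step 11 (reduction of C8 in the presence of the α-chloro C6 carbonyl and the electrophilic C1; risks are reduction at C6 and conjugate reduction). The fallback changes the order so that the reduction is done before the chlorine activates C6, and sets out from 16. Me4NBH(OAc)3 in MeCN/AcOH gives (7S,8R)-3-[(1E,3R,4S,5S)-3,4-dihydroxy-3,5-dimethylhept-1-en-1-yl]-7,8-dihydroxy-7-methyl-7,8-dihydro-6H-isochromen-6-one F4. N-Chlorosuccinimide in MeCN then chlorinates C5, and the route comes back at 18.

Further compounds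
F1 | step 4 | (6S,7S)-6-[(4-methoxybenzyl)oxy]-7-methyl-1-(trimethylsilyl)nona-1,3-diyn-5-one | CC[C@H](C)[C@H](OCc1ccc(OC)cc1)C(=O)C#CC#C[Si](C)(C)C
F2 | step 4 | (5R,6S,7S)-6-[(4-methoxybenzyl)oxy]-5,7-dimethyl-1-(trimethylsilyl)nona-1,3-diyn-5-ol | CC[C@H](C)[C@H](OCc1ccc(OC)cc1)[C@](C)(O)C#CC#C[Si](C)(C)C
F3 | step 9 | 3-[(1E,3R,4S,5S)-3,4-dihydroxy-3,5-dimethylhept-1-en-1-yl]-6,8-dihydroxy-7-methylisochromenylium trifluoroacetate | CC[C@H](C)[C@H](O)[C@](C)(O)/C=C/c1cc2cc(O)c(C)c(O)c2c[o+]1.[O-]C(=O)C(F)(F)F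
F4 | step 11 | (7S,8R)-3-[(1E,3R,4S,5S)-3,4-dihydroxy-3,5-dimethylhept-1-en-1-yl]-7,8-dihydroxy-7-methyl-7,8-dihydro-6H-isochromen-6-one | CC[C@H](C)[C@H](O)[C@](C)(O)/C=C/C1=CC2=CC(=O)[C@@](C)(O)[C@H](O)C2=CO1
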